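**Retrosynthetic overview**
- The target is PGE2 1,15-lactone 11-acetate. The acetate and the free 11-OH come last, the 5Z-alkene comes from semi-hydrogenation of a 5,6-cycloalkyne, and the 13-membered lactone comes from ring-closing alkyne metathesis of a C15 hept-5-ynoate / C8 but-2-ynyl diyne.
- Key step: the C15–O bond, the 15S centre and the 13E geometry are made together by a double [2,3]-sigmatropic sulfenate–sulfoxide (Mislow–Evans) relay from a (13Z,15R)-allylic alcohol.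
- That alcohol comes from a three-component coupling of (R)-4-silyloxycyclopentenone, a cis-alkenyl zincate made from (R)-oct-1-yn-3-ol, and 1-iodobut-2-yne. C11 is bought, C12 and C8 are set trans,trans by C11, and C15 derives from the octynol carbinol.
- Ring order: the cyclopentanone ring is bought intact; the macrolactone is closed in step 7 of 10.

Assumption: 1-iodobut-2-yne and hept-5-ynoic acid are taken as catalogue compounds; atom labels C1–C20 follow prostaglandin numbering.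

**Route**

Step 1
Reactants: 1 (3R)-oct-1-yn-3-ol
Product: 2 (3R)-1-iodooct-1-yn-3-ol
Conditions: NIS, AgNO3 (10 mol %), acetone, rt, dark
Reagents that add atoms: N-iodosuccinimide, O=C1CCC(=O)N1I
Why: Silver-catalysed electrophilic iodination of the terminal alkyne C–H gives the 1-iodoalkyne and leaves the bought C3 carbinol centre untouched.

Step 2
Reactants: 2 (3R)-1-iodooct-1-yn-3-ol
Product: 3 (1Z,3R)-1-iodooct-1-en-3-ol
Conditions: 2-nitrobenzenesulfonohydrazide, Et3N, THF/i-PrOH, rt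
Reagents that add atoms: none
Why: Diimide reduction transfers both hydrogens to the same face of the iodoalkyne, so only the Z-iodoalkene forms and the C–I bond and C3 are not affected.

Step 3
Reactants: 3 (1Z,3R)-1-iodooct-1-en-3-ol
Product: 4 (1Z,3R)-1-iodo-3-[(2-methoxypropan-2-yl)oxy]oct-1-ene
Conditions: 2-methoxypropene, PPTS (cat.), CH2Cl2, 0 °C
Reagents that add atoms: 2-methoxypropene, COC(C)=C
Why: Acid-catalysed acetalisation gives a base-stable MOP acetal that adds no stereocentre and, unlike a silyl ether, cannot migrate onto the cis-alkenyl anion.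

Step 4
Reactants: 4 (1Z,3R)-1-iodo-3-[(2-methoxypropan-2-yl)oxy]oct-1-ene; 5 (4R)-4-[(tert-butyldimethylsilyl)oxy]cyclopent-2-en-1-one; 6 1-iodobut-2-yne
Product: 11 (2R,3R,4R)-2-(but-2-yn-1-yl)-4-[(tert-butyldimethylsilyl)oxy]-3-[(1Z,3R)-3-hydroxyoct-1-en-1-yl]cyclopentan-1-one, via Z-alkenyllithium 7 (not isolated), via lithium alkenyl(dimethyl)zincate 8 (not isolated), via zinc enolate 9 (not isolated), via MOP-protected ketone 10 (not isolated)
Conditions: t-BuLi (2 equiv), Et2O, −78 °C; Me2Zn, THF, −78 °C; 5, −78 °C; HMPA, 6 (5 equiv), −78 to −40 °C; NH4Cl aq; AcOH/THF/H2O, rt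
Reagents that add atoms: none
Why: Noyori-type three-component coupling in which iodine–lithium exchange keeps the Z geometry, the zincate adds 1,4 anti to the C11 silyloxy group (C12 R), the enolate is alkylated anti to the new C12 chain (C8 R), and the mildly acidic work-up hydrolyses the MOP acetal.

Step 5
Reactants: 11 (2R,3R,4R)-2-(but-2-yn-1-yl)-4-[(tert-butyldimethylsilyl)oxy]-3-[(1Z,3R)-3-hydroxyoct-1-en-1-yl]cyclopentan-1-one
Product: 15 (2R,3R,4R)-2-(but-2-yn-1-yl)-4-[(tert-butyldimethylsilyl)oxy]-3-[(1E,3S)-3-hydroxyoct-1-en-1-yl]cyclopentan-1-one, via Z-allylic benzenesulfenate 12 (not isolated), via C13 allylic sulfoxide 13 (not isolated), via E-allylic benzenesulfenate 14 (not isolated)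
Conditions: PhSCl, Et3N, THF, −78 °C to rt; then P(OMe)3, MeOH, rt
Reagents that add atoms: none
Why: Mislow–Evans relay in which the sulfenate of the Z-allylic alcohol shifts suprafacially ([2,3]) to the 13S sulfoxide with a 14E alkene (C15–H in-plane to avoid allylic strain), a second [2,3] shift with the ring carbon pseudo-equatorial returns oxygen to the opposite face of C15, and P(OMe)3 traps that sulfenate, so 15R/13Z becomes 15S/13E by chirality transfer from the bought centre.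

Step 6
Reactants: 15 (2R,3R,4R)-2-(but-2-yn-1-yl)-4-[(tert-butyldimethylsilyl)oxy]-3-[(1E,3S)-3-hydroxyoct-1-en-1-yl]cyclopentan-1-one; 16 hept-5-ynoic acid
Product: 17 (1E,3S)-1-[(1R,2R,5R)-2-(but-2-yn-1-yl)-5-[(tert-butyldimethylsilyl)oxy]-3-oxocyclopentyl]oct-1-en-3-yl hept-5-ynoate
Conditions: DCC, DMAP (cat.), CH2Cl2, 0 °C to rt
Reagents that add atoms: none
Why: Steglich esterification acylates the only free hydroxyl at oxygen, so C15 keeps its S configuration, and the conditions are mild enough for the β-silyloxy ketone.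

Step 7
Reactants: 17 (1E,3S)-1-[(1R,2R,5R)-2-(but-2-yn-1-yl)-5-[(tert-butyldimethylsilyl)oxy]-3-oxocyclopentyl]oct-1-en-3-yl hept-5-ynoate
Product: 18 (8R,11R,12R,13E,15S)-11-[(tert-butyldimethylsilyl)oxy]-9-oxoprost-13-en-5-yn-1,15-olide
Conditions: Mo[N(t-Bu)(3,5-Me2C6H3)]3 (10 mol %), CH2Cl2/toluene, 80 °C, 0.005 M
Reagents that add atoms: none
Why: Ring-closing alkyne metathesis of the two methyl-capped alkynes is driven by loss of volatile but-2-yne at high dilution and closes the 13-membered lactone without touching the 13E-alkene, ketone or silyl ether; no stereocentre is formed.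

Step 8
Reactants: 18 (8R,11R,12R,13E,15S)-11-[(tert-butyldimethylsilyl)oxy]-9-oxoprost-13-en-5-yn-1,15-olide
Product: 19 (5Z,8R,11R,12R,13E,15S)-11-[(tert-butyldimethylsilyl)oxy]-9-oxoprosta-5,13-dien-1,15-olide
Conditions: H2 (1 atm), Pd/CaCO3 poisoned with Pb(OAc)2, quinoline, EtOAc/hexane, rt
Reagents that add atoms: none
Why: Lindlar semi-hydrogenation adds H2 syn to the ring alkyne to give only the 5Z-alkene, and the poisoned catalyst leaves the 13E-alkene alone.

Step 9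
Reactants: 19 (5Z,8R,11R,12R,13E,15S)-11-[(tert-butyldimethylsilyl)oxy]-9-oxoprosta-5,13-dien-1,15-olide
Product: 20 (5Z,8R,11R,12R,13E,15S)-11-hydroxy-9-oxoprosta-5,13-dien-1,15-olide (PGE2 1,15-lactone)
Conditions: HF aq (48 %), MeCN, 0 °C to rt
Reagents that add atoms: none
Why: Fluoride-driven desilylation under weakly acidic conditions frees the 11-OH without β-elimination of the β-hydroxy ketone or cleavage of the allylic lactone.

Step 10
Reactants: 20 (5Z,8R,11R,12R,13E,15S)-11-hydroxy-9-oxoprosta-5,13-dien-1,15-olide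
Product: 21 (5Z,8R,11R,12R,13E,15S)-11-acetoxy-9-oxoprosta-5,13-dien-1,15-olide (PGE2 1,15-lactone 11-acetate)
Conditions: Ac2O, pyridine, 0 °C to rt
Reagents that add atoms: acetic anhydride, CC(=O)OC(C)=O
Why: O-Acylation of the single free hydroxyl with retention at C11, run without DMAP and at low temperature so the β-acetoxy ketone does not eliminate to the PGA-type enone.

**Compound list**

1 | (3R)-oct-1-yn-3-ol | CCCCC[C@@H](O)C#C | starting material
2 | (3R)-1-iodooct-1-yn-3-ol | CCCCC[C@@H](O)C#CI | intermediate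
3 | (1Z,3R)-1-iodooct-1-en-3-ol | CCCCC[C@@H](O)/C=C\I | intermediate
4 | (1Z,3R)-1-iodo-3-[(2-methoxypropan-2-yl)oxy]oct-1-ene | CCCCC[C@@H](OC(C)(C)OC)/C=C\I | intermediate
5 | (4R)-4-[(tert-butyldimethylsilyl)oxy]cyclopent-2-en-1-one | O=C1C=C[C@H](O[Si](C)(C)C(C)(C)C)C1 | starting material
6 | 1-iodobut-2-yne | CC#CCI | starting material
7 | [(1Z,3R)-3-[(2-methoxypropan-2-yl)oxy]oct-1-en-1-yl]lithium | CCCCC[C@@H](OC(C)(C)OC)/C=C\[Li] | intermediate
8 | lithium dimethyl[(1Z,3R)-3-[(2-methoxypropan-2-yl)oxy]oct-1-en-1-yl]zincate | CCCCC[C@@H](OC(C)(C)OC)/C=C\[Zn-](C)C.[Li+] | intermediate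
9 | lithium dimethylzincate enolate (C8=C9–O–Zn) of (3R,4R)-4-[(tert-butyldimethylsilyl)oxy]-3-[(1Z,3R)-3-[(2-methoxypropan-2-yl)oxy]oct-1-en-1-yl]cyclopentan-1-one | CCCCC[C@@H](OC(C)(C)OC)/C=C\[C@H]1[C@H](O[Si](C)(C)C(C)(C)C)CC(O[Zn-](C)C)=C1.[Li+] | intermediate
10 | (2R,3R,4R)-2-(but-2-yn-1-yl)-4-[(tert-butyldimethylsilyl)oxy]-3-[(1Z,3R)-3-[(2-methoxypropan-2-yl)oxy]oct-1-en-1-yl]cyclopentan-1-one | CCCCC[C@@H](OC(C)(C)OC)/C=C\[C@H]1[C@H](O[Si](C)(C)C(C)(C)C)CC(=O)[C@@H]1CC#CC | intermediate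
11 | (2R,3R,4R)-2-(but-2-yn-1-yl)-4-[(tert-butyldimethylsilyl)oxy]-3-[(1Z,3R)-3-hydroxyoct-1-en-1-yl]cyclopentan-1-one | CCCCC[C@@H](O)/C=C\[C@H]1[C@H](O[Si](C)(C)C(C)(C)C)CC(=O)[C@@H]1CC#CC | intermediate
12 | benzenesulfenate ester (C15–O–SPh, 13Z,15R) of 11 | CCCCC[C@@H](OSc1ccccc1)/C=C\[C@H]2[C@H](O[Si](C)(C)C(C)(C)C)CC(=O)[C@@H]2CC#CC | intermediate
13 | (2R,3R,4R)-3-[(1S,2E)-1-(benzenesulfinyl)oct-2-en-1-yl]-2-(but-2-yn-1-yl)-4-[(tert-butyldimethylsilyl)oxy]cyclopentan-1-one (either configuration at sulfur) | CCCCC/C=C/[C@H](S(=O)c1ccccc1)[C@H]2[C@H](O[Si](C)(C)C(C)(C)C)CC(=O)[C@@H]2CC#CC | intermediate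
14 | benzenesulfenate ester (C15–O–SPh, 13E,15S) of 15 | CCCCC[C@H](OSc1ccccc1)/C=C/[C@H]2[C@H](O[Si](C)(C)C(C)(C)C)CC(=O)[C@@H]2CC#CC | intermediate
15 | (2R,3R,4R)-2-(but-2-yn-1-yl)-4-[(tert-butyldimethylsilyl)oxy]-3-[(1E,3S)-3-hydroxyoct-1-en-1-yl]cyclopentan-1-one | CCCCC[C@H](O)/C=C/[C@H]1[C@H](O[Si](C)(C)C(C)(C)C)CC(=O)[C@@H]1CC#CC | intermediate
16 | hept-5-ynoic acid | CC#CCCCC(=O)O | starting material
17 | (1E,3S)-1-[(1R,2R,5R)-2-(but-2-yn-1-yl)-5-[(tert-butyldimethylsilyl)oxy]-3-oxocyclopentyl]oct-1-en-3-yl hept-5-ynoate | CCCCC[C@H](OC(=O)CCCC#CC)/C=C/[C@H]1[C@H](O[Si](C)(C)C(C)(C)C)CC(=O)[C@@H]1CC#CC | intermediate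
18 | (8R,11R,12R,13E,15S)-11-[(tert-butyldimethylsilyl)oxy]-9-oxoprost-13-en-5-yn-1,15-olide | CCCCC[C@H]1/C=C/[C@H]2[C@H](O[Si](C)(C)C(C)(C)C)CC(=O)[C@@H]2CC#CCCCC(=O)O1 | intermediate
19 | (5Z,8R,11R,12R,13E,15S)-11-[(tert-butyldimethylsilyl)oxy]-9-oxoprosta-5,13-dien-1,15-olide | CCCCC[C@H]1/C=C/[C@H]2[C@H](O[Si](C)(C)C(C)(C)C)CC(=O)[C@@H]2C/C=C\CCCC(=O)O1 | intermediate
20 | (5Z,8R,11R,12R,13E,15S)-11-hydroxy-9-oxoprosta-5,13-dien-1,15-olide | CCCCC[C@H]1/C=C/[C@H]2[C@H](O)CC(=O)[C@@H]2C/C=C\CCCC(=O)O1 | intermediate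
21 | (5Z,8R,11R,12R,13E,15S)-11-acetoxy-9-oxoprosta-5,13-dien-1,15-olide | CCCCC[C@H]1/C=C/[C@H]2[C@H](OC(C)=O)CC(=O)[C@@H]2C/C=C\CCCC(=O)O1 | target

**Step count and risks**

Total steps: 10. Longest linear sequence: 10 steps (1 to 21); compounds 5, 6 and 16 enter as bought.

Three steps most likely to fail:

Step 4 (three-component coupling). The propargylic alkylation of enolate 9 can be slow, and proton transfer then leads to loss of the 11-silyloxy group. The fallback sets out from zinc enolate 9: instead of being alkylated, 9 is intercepted at −78 °C with but-2-ynal in an aldol reaction to give the C7 carbinol, 2-(1-hydroxybut-2-yn-1-yl) ketone F1 (mixture at C7). PhOC(S)Cl/pyridine converts it into the O-phenyl thionocarbonate F2. Radical deoxygenation with Bu3SnH/AIBN in toluene at 80 °C removes the C7 oxygen and comes back to the route at 10, which is hydrolysed to 11 as before.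

Step 5 (sulfenate–sulfoxide relay). Sulfenyl chloride may add to the π bonds, or the relay may give 13Z/13E or C15 mixtures. The fallback sets out from enone 5 and abandons the relay: bought (3S)-oct-1-yn-3-ol is protected with 2-methoxypropene/PPTS as (3S)-3-[(2-methoxypropan-2-yl)oxy]oct-1-yne F3. Hydrozirconation with Cp2Zr(H)Cl followed by I2 gives (1E,3S)-1-iodo-3-[(2-methoxypropan-2-yl)oxy]oct-1-ene F4. F4 replaces 4 in the t-BuLi/Me2Zn coupling with 5 and 6 to give the (13E,15S) MOP-protected ketone F5, and the same AcOH/THF/H2O work-up comes back to the route at 15.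

Step 7 (ring-closing alkyne metathesis). The molybdenum catalyst may be deactivated by the ketone or give oligomers. The fallback sets out from 17 and changes the ring-closing reaction: both triple bonds are semi-hydrogenated (H2, Pd/CaCO3 poisoned with Pb(OAc)2, quinoline) to the (Z,Z)-diene ester F6. Stereoretentive ring-closing olefin metathesis with Ru(SIMes)(3,6-Cl2C6H2S2)(=CH-C6H4-2-O-i-Pr) (SIMes = 1,3-dimesitylimidazolidin-2-ylidene) in THF at 40 °C expels (Z)-but-2-ene and keeps the Z geometry, coming back to the route at 19.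

**Further compounds**

F1 | step 4 | (2S,3R,4R)-4-[(tert-butyldimethylsilyl)oxy]-2-(1-hydroxybut-2-yn-1-yl)-3-[(1Z,3R)-3-[(2-methoxypropan-2-yl)oxy]oct-1-en-1-yl]cyclopentan-1-one (mixture at the carbinol) | CCCCC[C@@H](OC(C)(C)OC)/C=C\[C@H]1[C@H](O[Si](C)(C)C(C)(C)C)CC(=O)[C@@H]1C(O)C#CC
F2 | step 4 | O-phenyl thionocarbonate of F1 | CCCCC[C@@H](OC(C)(C)OC)/C=C\[C@H]1[C@H](O[Si](C)(C)C(C)(C)C)CC(=O)[C@@H]1C(OC(=S)Oc2ccccc2)C#CC
F3 | step 5 | (3S)-3-[(2-methoxypropan-2-yl)oxy]oct-1-yne | CCCCC[C@H](OC(C)(C)OC)C#C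
F4 | step 5 | (1E,3S)-1-iodo-3-[(2-methoxypropan-2-yl)oxy]oct-1-ene | CCCCC[C@H](OC(C)(C)OC)/C=C/I
F5 | step 5 | (2R,3R,4R)-2-(but-2-yn-1-yl)-4-[(tert-butyldimethylsilyl)oxy]-3-[(1E,3S)-3-[(2-methoxypropan-2-yl)oxy]oct-1-en-1-yl]cyclopentan-1-one | CCCCC[C@H](OC(C)(C)OC)/C=C/[C@H]1[C@H](O[Si](C)(C)C(C)(C)C)CC(=O)[C@@H]1CC#CC
F6 | step 7 | (1E,3S)-1-[(1R,2R,5R)-2-[(2Z)-but-2-en-1-yl]-5-[(tert-butyldimethylsilyl)oxy]-3-oxocyclopentyl]oct-1-en-3-yl (5Z)-hept-5-enoate | CCCCC[C@H](OC(=O)CCC/C=C\C)/C=C/[C@H]1[C@H](O[Si](C)(C)C(C)(C)C)CC(=O)[C@@H]1C/C=C\C
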